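**Retrosynthetic overview**
1. The target comes from a 1,4-diketone (ring A ketone and norbornanone) by equatorial methyl addition and exo-face hydride reduction; its two α-CH centres (the A/B ring-fusion CH and the neighbouring norbornane CH) equilibrate to their thermodynamically preferred configurations. Bromine comes from an alkenyl bromide by hydrogen-atom-transfer reduction, and the isopropyl group from the acetyl group of butenone.
2. Key disconnection: the bond between the A/B ring-fusion CH and the norbornane CH next to the CHOH carbon. It is formed when a norbornene silyl enol ether attacks a ketal-derived oxocarbenium ion of ring A, in the same flask in which the norbornane has just been made by Diels–Alder reaction of a 2-silyloxycyclopentadiene with butenone.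
3. Enabling feature: the norbornane C–OH carbon lies between a bridgehead CH and the bond-forming CH, so its enol ether can only point at that CH and arises regiospecifically from the cycloaddition. In ring A the CHBr carbon and the ring-fusion CH sit 1,3 across the quaternary methyl carbon, so ring A is a 2-methylcyclohexane-1,3-dione whose two carbonyls become the electrophile (as ketal) and the bromine handle.
4. Order of ring formation: ring A (bromine-bearing cyclohexane, from the dione) and a cyclopentenone are bought; step 7 makes the norbornane (rings C and D) and then ring B (central cyclohexane). The quaternary methyl stereocentre is set earlier, in step 3, by desymmetrizing transfer hydrogenation.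

Key step: step 7

Remark: the sense of induction in the two catalyst-controlled steps (3 and 7) is assigned from the accepted stereochemical models; if either proved opposite, the mirror-image catalyst would be used. The carbinol centre made in step 3 is removed again in step 5.

**Step 1**
Reactants: 1 3-ethoxycyclopent-2-en-1-one; 2 vinylmagnesium bromide
Product: 4 3-ethenylcyclopent-2-en-1-one, via 1,2-adduct 3 (not isolated)
Conditions: THF, 0 °C; then 1 M HCl, 23 °C
Reagents that add atoms: water (O)
Why: Stork–Danheiser transposition, in which 1,2-addition to the vinylogous ester and acid hydrolysis of the enol ether with loss of water should give the 3-substituted enone; no stereocenter is formed.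

**Step 2**
Reactants: 4 3-ethenylcyclopent-2-en-1-one; 5 2-methylcyclohexane-1,3-dione
Product: 6 2-methyl-2-[2-(3-oxocyclopent-1-en-1-yl)ethyl]cyclohexane-1,3-dione
Conditions: Et3N (0.2 equiv), DMF, 23 → 40 °C
Reagents that add atoms: none
Why: vinylogous (1,6) Michael addition of the soft dione enolate to the unhindered terminus of the dienone, the extended enol returning to the conjugated cyclopentenone; the new quaternary carbon is still prochiral.

**Step 3**
Reactants: 6 triketone
Product: 7 (2R,3R)-3-hydroxy-2-methyl-2-[2-(3-oxocyclopent-1-en-1-yl)ethyl]cyclohexan-1-one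
Conditions: RuCl(p-cymene)[(R,R)-TsDPEN] (1 mol %), HCO2H/Et3N 5:2, CH2Cl2, 23 °C
Reagents that add atoms: none
Why: Noyori asymmetric transfer hydrogenation should desymmetrize the 2,2-disubstituted 1,3-dione (its activated, non-conjugated carbonyls react much faster than the enone), the catalyst choosing one enantiotopic carbonyl and so setting the configuration of the quaternary methyl carbon, with hydride entering anti to the larger chain.

**Step 4**
Reactants: 7 hydroxy diketone
Product: 8 3-{2-[(6R,7R)-7-hydroxy-6-methyl-1,4-dioxaspiro[4.5]decan-6-yl]ethyl}cyclopent-2-en-1-one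
Conditions: ethylene glycol, PPTS, benzene, reflux (Dean–Stark)
Reagents that add atoms: ethylene glycol (OCCO)
Why: acid-catalysed ketalization should take the saturated ketone and leave the conjugated enone, the chemoselectivity known from the Wieland–Miescher ketone; no new stereocenter.

**Step 5**
Reactants: 8 hydroxy ketal
Product: 9 3-{2-[(6R)-6-methyl-7-oxo-1,4-dioxaspiro[4.5]decan-6-yl]ethyl}cyclopent-2-en-1-one
Conditions: Dess–Martin periodinane, NaHCO3, CH2Cl2, 23 °C
Reagents that add atoms: none
Why: Dess–Martin oxidation returns the carbinol to a ketone, so the two former dione carbonyls are now different (ketal and ketone) around a configurationally defined quaternary carbon.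

**Step 6**
Reactants: 9 keto ketal
Product: 11 2-(TBSO)-4-{2-[(6R)-7-(TBSO)-6-methyl-1,4-dioxaspiro[4.5]dec-7-en-6-yl]ethyl}cyclopenta-1,3-diene, via dilithium bis-enolate 10 (not isolated)
Conditions: LiN(i-Pr)2 (2.3 equiv), THF, −78 °C; TBSOTf (2.5 equiv), −78 °C; Et3N
Reagents that add atoms: tert-butyldimethylsilyl triflate (CC(C)(C)[Si](C)(C)OS(=O)(=O)C(F)(F)F)
Why: kinetic deprotonation should remove the α′-proton of the enone (cross-conjugated dienolate) and the only enolizable α-proton of the ring A ketone (its other side is quaternary), and O-silylation then gives the 2-silyloxydiene and a masked ring A ketone while the ketal is untouched.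

**Step 7**
Reactants: 11 bis(silyl enol ether); 12 but-3-en-2-one
Product: 14 tetracyclic β-alkoxy ketone (endo-acetyl norbornanone fused bridgehead/exo to ring B; tertiary 2-(TBSO)ethyl ether at the A/B fusion carbon; ring A TBS enol ether), via Diels–Alder adduct 13 (not isolated)
Conditions: 12 (1.2 equiv), oxazaborolidinium triflimide from (S)-α,α-diphenylprolinol and o-tolylboronic acid (20 mol %), CH2Cl2, −78 °C; then TBSOTf (0.3 equiv), −78 → −30 °C; Et3N
Reagents that add atoms: none
Why: The oxazaborolidinium-activated enone should undergo an endo, "para"-regioselective Diels–Alder reaction with the 2-silyloxycyclopentadiene (closest precedent: oxazaborolidinium-catalysed cycloadditions of 2-silyloxydienes with vinyl ketones), the unsubstituted nucleophilic diene terminus bonding to the CH2 of the enone and the substituted terminus to the acyl-bearing carbon; this [4+2] closure makes the norbornene, with both bridgeheads set by the catalyst-controlled face and the acetyl carbon endo by the Alder rule. TBSOTf then opens the dioxolane to an oxocarbenium ion, which is trapped by the norbornene silyl enol ether (intramolecular Mukaiyama aldol-type addition to a ketal, 6-(enolexo)-exo-trig), closing ring B through the bond between the future A/B ring-fusion carbon and the norbornane CH; the silyl group ends on the ring-opened glycol oxygen, so TBSOTf is catalytic. Regioselectivity is built in, because the other α-carbon of the norbornane carbonyl is a bridgehead and the ring A enol ether could only reach the cation through a four-membered ring. The new norbornane CH is set by exo attack, the endo face being covered by the endo acetyl group, and the configuration of the tertiary ether carbon is of no consequence because that carbon becomes sp2 in step 11. No choice between the two ring A carbonyls is needed, since only the ketal is electrophilic, so the quaternary methyl centre from step 3 is carried over unchanged.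

**Step 8**
Reactants: 14 β-alkoxy ketone
Product: 15 isopropenyl analogue of 14
Conditions: Cp2Ti(μ-Cl)(μ-CH2)AlMe2 (Tebbe reagent, 1.2 equiv), pyridine (cat.), THF/toluene, −40 → 0 °C
Reagents that add atoms: Tebbe reagent Cp2Ti(μ-Cl)(μ-CH2)AlMe2 (C[Al-]1(C)C[Ti]([Cl+]1)(C1C=CC=C1)C1C=CC=C1)
Why: Tebbe methylenation should convert the methyl ketone into the isopropenyl group without base, so the endo configuration next to the carbonyl is kept, while the neopentyl-type norbornanone and the enol ether do not react.

**Step 9**
Reactants: 15 isopropenyl silyl enol ether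
Product: 16 ring A enol triflate
Conditions: CsF, PhNTf2, DME, 23 °C
Reagents that add atoms: N-phenylbis(trifluoromethanesulfonimide) (O=S(=O)(N(c1ccccc1)S(=O)(=O)C(F)(F)F)C(F)(F)F)
Why: fluoride should cleave the silyl enol ether (much faster than the alkyl silyl ether) to a regiodefined cesium enolate, which is O-triflated; no stereocenter.

**Step 10**
Reactants: 16 enol triflate
Product: 17 ring A alkenyl bromide
Conditions: Ni(OAc)2·4H2O (10 mol %), 1,5-cyclooctadiene (25 mol %), Zn (20 mol %), LiBr, DMA/THF, 23 °C
Reagents that add atoms: lithium bromide ([Li+].[Br-])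
Why: nickel-catalysed halide exchange of an enol triflate (oxidative addition, triflate/bromide exchange, reductive elimination) should give the alkenyl bromide; ketone, ethers and the 1,1-disubstituted alkene are tolerated.

**Step 11**
Reactants: 17 alkenyl bromide β-alkoxy ketone
Product: 18 tetracyclic enone (tetrasubstituted alkene between the A/B fusion carbon and the norbornane carbon, conjugated with the norbornanone; alkenyl bromide; isopropenyl)
Conditions: DBU, toluene, 80 °C
Reagents that add atoms: none
Why: E1cB elimination of the β-alkoxy group should give the tetrasubstituted enone and relieve the compression at the tertiary ether carbon; it is safe at this point because no epimerizable acyl group is left.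

**Step 12**
Reactants: 18 enone
Product: 19 bromo enone (equatorial CHBr cis to the angular methyl; isopropyl)
Conditions: Co(acac)2 (25 mol %), t-BuOOH, Et3SiH, 1,4-cyclohexadiene, n-PrOH, 23 °C
Reagents that add atoms: none
Why: metal-hydride hydrogen-atom-transfer hydrogenation of the alkenyl bromide gives an α-bromoalkyl radical that should take hydrogen from 1,4-cyclohexadiene on the face opposite the axial angular methyl, leaving bromine equatorial and cis to that methyl; the isopropenyl group is reduced by the same mechanism, and the hindered, electron-poor tetrasubstituted enone should not react.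

**Step 13**
Reactants: 19 bromo enone
Product: 20 ene-1,4-dione
Conditions: Rh2(cap)4 (dirhodium tetracaprolactamate, 1 mol %), t-BuOOH (70 % aq.), 1,2-dichloroethane, 40 °C
Reagents that add atoms: tert-butyl hydroperoxide (CC(C)(C)OO)
Why: Rh2(cap)4/t-BuOOH allylic oxidation of an enone to an ene-dione; the ring A CH2 next to the alkene is the only allylic C–H in the molecule.

**Step 14**
Reactants: 20 ene-dione
Product: 21 1,4-diketone (rings A/B trans-fused, ring B exo on the norbornane)
Conditions: Zn, AcOH, 23 → 60 °C
Reagents that add atoms: none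
Why: Zn/AcOH reduction of the ene-1,4-dione; both new CH centres are α to a ketone and should equilibrate in the acid to the one unstrained isomer, since the cis-A/B isomer would put a ring A carbon syn-axial to the methano bridge and the endo isomer would collide with the endo isopropyl group.

**Step 15**
Reactants: 21 1,4-diketone
Product: 22 hydroxy ketone (axial tertiary alcohol, equatorial methyl)
Conditions: MeLi, CeCl3, THF, −78 °C; aq. NH4Cl
Reagents that add atoms: methyllithium ([Li]C)
Why: organocerium 1,2-addition (weakly basic, so no enolization next to the γ-bromide) should occur at the cyclohexanone and not at the hindered norbornanone, from the equatorial side because the axial path is blocked by the 1,3-diaxial angular methyl, which gives the axial alcohol.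

**Step 16**
Reactants: 22 hydroxy ketone
Product: 23 target (CNP0295684.1)
Conditions: NaBH4, MeOH, 0 °C
Reagents that add atoms: none
Why: hydride reduction of the norbornanone from the exo face should give the endo alcohol.

**Compound list**
1 | 3-ethoxycyclopent-2-en-1-one | CCOC1=CC(=O)CC1 | starting material
2 | vinylmagnesium bromide | C=C[Mg]Br | starting material
3 | 3-ethoxy-1-ethenylcyclopent-2-en-1-ol (1,2-adduct) | C=CC1(O)C=C(OCC)CC1 | intermediate (not isolated)
4 | 3-ethenylcyclopent-2-en-1-one | C=CC1=CC(=O)CC1 | intermediate
5 | 2-methylcyclohexane-1,3-dione | CC1C(=O)CCCC1=O | starting material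
6 | 2-methyl-2-[2-(3-oxocyclopent-1-en-1-yl)ethyl]cyclohexane-1,3-dione | CC1(CCC2=CC(=O)CC2)C(=O)CCCC1=O | intermediate
7 | (2R,3R)-3-hydroxy-2-methyl-2-[2-(3-oxocyclopent-1-en-1-yl)ethyl]cyclohexan-1-one | O=C1C=C(CC[C@]2(C)[C@H](O)CCCC2=O)CC1 | intermediate
8 | 3-{2-[(6R,7R)-7-hydroxy-6-methyl-1,4-dioxaspiro[4.5]decan-6-yl]ethyl}cyclopent-2-en-1-one | O=C1C=C(CC[C@]2(C)[C@H](O)CCCC23OCCO3)CC1 | intermediate
9 | 3-{2-[(6R)-6-methyl-7-oxo-1,4-dioxaspiro[4.5]decan-6-yl]ethyl}cyclopent-2-en-1-one | O=C1C=C(CC[C@]2(C)C(=O)CCCC23OCCO3)CC1 | intermediate
10 | dilithium bis-enolate of 9 (cross-conjugated dienolate and ring A enolate) | [Li+].[Li+].[O-]C1=CCC(CC[C@]2(C)C([O-])=CCCC23OCCO3)=C1 | intermediate (not isolated)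
11 | 2-(TBSO)-4-{2-[(6R)-7-(TBSO)-6-methyl-1,4-dioxaspiro[4.5]dec-7-en-6-yl]ethyl}cyclopenta-1,3-diene | CC(C)(C)[Si](C)(C)OC1=CCC(CC[C@]2(C)C(O[Si](C)(C)C(C)(C)C)=CCCC23OCCO3)=C1 | intermediate
12 | but-3-en-2-one | CC(=O)C=C | starting material
13 | Diels–Alder adduct: 2-(TBSO)norborn-2-ene with endo acetyl next to the substituted bridgehead, which carries the ring A ethyl chain | CC(=O)[C@@H]1C[C@H]2C[C@]1(CC[C@]3(C)C(O[Si](C)(C)C(C)(C)C)=CCCC34OCCO4)C=C2O[Si](C)(C)C(C)(C)C | intermediate (not isolated)
14 | tetracyclic β-alkoxy ketone: endo-acetyl norbornanone, ring B fused bridgehead/exo, tertiary 2-(TBSO)ethyl ether at the A/B fusion carbon (O toward the methano bridge), ring A TBS enol ether | CC(=O)[C@@H]1C[C@H]2C[C@@]13CC[C@]1(C)C(O[Si](C)(C)C(C)(C)C)=CCC[C@@]1(OCCO[Si](C)(C)C(C)(C)C)[C@@H]3C2=O | intermediate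
15 | isopropenyl analogue of 14 (endo isopropenyl) | CC(=C)[C@@H]1C[C@H]2C[C@@]13CC[C@]1(C)C(O[Si](C)(C)C(C)(C)C)=CCC[C@@]1(OCCO[Si](C)(C)C(C)(C)C)[C@@H]3C2=O | intermediate
16 | ring A enol triflate of 15 | CC(=C)[C@@H]1C[C@H]2C[C@@]13CC[C@]1(C)C(OS(=O)(=O)C(F)(F)F)=CCC[C@@]1(OCCO[Si](C)(C)C(C)(C)C)[C@@H]3C2=O | intermediate
17 | ring A alkenyl bromide (β-alkoxy ketone) | CC(=C)[C@@H]1C[C@H]2C[C@@]13CC[C@]1(C)C(Br)=CCC[C@@]1(OCCO[Si](C)(C)C(C)(C)C)[C@@H]3C2=O | intermediate
18 | tetracyclic enone with alkenyl bromide and endo isopropenyl | CC(=C)[C@@H]1C[C@H]2C[C@@]13CC[C@]1(C)C(Br)=CCCC1=C3C2=O | intermediate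
19 | bromo enone: equatorial CHBr cis to the angular methyl, endo isopropyl | CC(C)[C@@H]1C[C@H]2C[C@@]13CC[C@]1(C)[C@@H](Br)CCCC1=C3C2=O | intermediate
20 | ene-1,4-dione | CC(C)[C@@H]1C[C@H]2C[C@@]13CC[C@]1(C)[C@@H](Br)CCC(=O)C1=C3C2=O | intermediate
21 | saturated 1,4-diketone, A/B trans, ring B exo on the norbornane | CC(C)[C@@H]1C[C@H]2C[C@@]13CC[C@]1(C)[C@@H](Br)CCC(=O)[C@H]1[C@@H]3C2=O | intermediate
22 | hydroxy ketone with axial tertiary alcohol | CC(C)[C@@H]1C[C@H]2C[C@@]13CC[C@]1(C)[C@@H](Br)CC[C@@](C)(O)[C@H]1[C@@H]3C2=O | intermediate
23 | CNP0295684.1 | CC(C)[C@@H]1C[C@H]2C[C@@]13CC[C@]1(C)[C@@H](Br)CC[C@@](C)(O)[C@H]1[C@@H]3[C@H]2O | target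

**Step count and risks**
Total: 16 steps. Longest linear sequence: 16 steps (1 → 23).

Step 7. After the cycloaddition, closure of ring B may stall, because the oxocarbenium carbon must become tetrahedral with its oxygen pressed against the methano bridge; the enol ether is then lost by protodesilylation and the cation by proton loss. Incomplete face selectivity in the cycloaddition is a second source of loss. Fallback (from 6, back at 18): ring B is closed under thermodynamic control, with the masking of the two ring A carbonyls exchanged. Transfer hydrogenation of 6 with RuCl(p-cymene)[(S,S)-TsDPEN] gives the enantiomeric hydroxy diketone F1. Ketalization of its ketone gives hydroxy ketal F2, and Dess–Martin oxidation gives keto ketal F3, which has the ketone at the future ring-fusion carbon and the ketal at the future bromine carbon. LiN(i-Pr)2/TBSOTf gives bis(enol ether) F4, the same catalysed Diels–Alder reaction with 12 gives adduct F5 (isolated), and Tebbe methylenation gives isopropenyl compound F6. TBAF/AcOH frees both ketones to give diketone F7. KOt-Bu in t-BuOH at 40 °C then effects the intramolecular aldol condensation (norbornanone enolate onto the ring A ketone, same bond, then dehydration) to enone ketal F8. Aqueous HCl/THF gives enone ketone F9, KN(SiMe3)2/PhNTf2 gives enol triflate F10, and the bromide exchange of step 10 returns to 18.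

Step 12. Hydrogen-atom transfer may also reach the conjugated alkene (conjugate reduction), and the α-bromoalkyl radical may be reduced further with loss of bromide. Fallback (from 17, back at 19): the reduction is run before the enone exists. The same cobalt conditions applied to 17 give bromo β-alkoxy ketone F11, and DBU elimination as in step 11 gives 19.

Step 15. The organocerium reagent may add to the norbornanone as well, or enolize the diketone so that the enolate displaces the γ-bromide. Fallback (from 21, back at 23): the order of the two carbonyl additions is reversed. LiN(i-Pr)2 with Me3SiCl present (THF, −78 °C) masks the ring A ketone as its less substituted silyl enol ether F12. LiAlH4 at −78 °C reduces the norbornanone from the exo face to the endo alcohol F13. K2CO3/MeOH releases hydroxy ketone F14, and excess MeLi/CeCl3 then gives 23.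

**Further compounds**
F1 | step 7 | (2S,3S)-3-hydroxy-2-methyl-2-[2-(3-oxocyclopent-1-en-1-yl)ethyl]cyclohexan-1-one | O=C1C=C(CC[C@]2(C)C(=O)CCC[C@@H]2O)CC1
F2 | step 7 | dioxolane of F1 at the ketone | O=C1C=C(CC[C@]2(C)C3(OCCO3)CCC[C@@H]2O)CC1
F3 | step 7 | keto ketal (ketone and ketal exchanged relative to 9) | O=C1C=C(CC[C@]2(C)C3(OCCO3)CCCC2=O)CC1
F4 | step 7 | bis(TBS enol ether) of F3 | CC(C)(C)[Si](C)(C)OC1=CCC(CC[C@]2(C)C3(OCCO3)CCC=C2O[Si](C)(C)C(C)(C)C)=C1
F5 | step 7 | Diels–Alder adduct of F4 with 12 (endo acetyl) | CC(=O)[C@@H]1C[C@H]2C[C@]1(CC[C@]3(C)C4(OCCO4)CCC=C3O[Si](C)(C)C(C)(C)C)C=C2O[Si](C)(C)C(C)(C)C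
F6 | step 7 | isopropenyl analogue of F5 | CC(=C)[C@@H]1C[C@H]2C[C@]1(CC[C@]3(C)C4(OCCO4)CCC=C3O[Si](C)(C)C(C)(C)C)C=C2O[Si](C)(C)C(C)(C)C
F7 | step 7 | norbornanone/ring A diketone with ring A ketal | CC(=C)[C@@H]1C[C@H]2C[C@]1(CC[C@]3(C)C4(OCCO4)CCCC3=O)CC2=O
F8 | step 7 | tetracyclic enone with ring A ketal | CC(=C)[C@@H]1C[C@H]2C[C@@]13CC[C@]1(C)C4(OCCO4)CCCC1=C3C2=O
F9 | step 7 | tetracyclic enone with ring A ketone | CC(=C)[C@@H]1C[C@H]2C[C@@]13CC[C@]1(C)C(=O)CCCC1=C3C2=O
F10 | step 7 | tetracyclic enone with ring A enol triflate | CC(=C)[C@@H]1C[C@H]2C[C@@]13CC[C@]1(C)C(OS(=O)(=O)C(F)(F)F)=CCCC1=C3C2=O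
F11 | step 12 | bromo β-alkoxy ketone (reduced 17) | CC(C)[C@@H]1C[C@H]2C[C@@]13CC[C@]1(C)[C@@H](Br)CCC[C@@]1(OCCO[Si](C)(C)C(C)(C)C)[C@@H]3C2=O
F12 | step 15 | ring A trimethylsilyl enol ether of 21 | CC(C)[C@@H]1C[C@H]2C[C@@]13CC[C@]1(C)[C@@H](Br)CC=C(O[Si](C)(C)C)[C@H]1[C@@H]3C2=O
F13 | step 15 | endo norbornanol with ring A silyl enol ether | CC(C)[C@@H]1C[C@H]2C[C@@]13CC[C@]1(C)[C@@H](Br)CC=C(O[Si](C)(C)C)[C@H]1[C@@H]3[C@H]2O
F14 | step 15 | endo norbornanol with ring A ketone | CC(C)[C@@H]1C[C@H]2C[C@@]13CC[C@]1(C)[C@@H](Br)CCC(=O)[C@H]1[C@@H]3[C@H]2O
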